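**Retrosynthetic overview**
1. Target 17 comes from 16 by buffered fluoride removal of two phenolic silyl groups.
2. Key disconnection C3–aryl: racemic 3-bromochromanone 5 (C3 as an enolonium equivalent) plus arylzinc 15; an enantioconvergent Ni/pybox Negishi coupling sets C3 as S.
3. 5 comes from 5,7-dihydroxychroman-4-one 1 (rings A and C bought intact): 7-O-silylation, 5-O-methylation, α-bromination.
4. Aryl bromide 13 comes from 5-bromosalicylaldehyde 6 and chloroalkyne 7: O-propargylation, Baeyer–Villiger to the phenol, silylation, then propargyl Claisen/oxa-6π closure of the 2H-pyran ring.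
5. Ring order: chromanone (present from the start), then the dimethylpyran ring of the aryl fragment (step 7), then fragment union (step 8).

Assumption: 5,7-dihydroxychroman-4-one (1) is bought as a catalogue compound.
Assumption: one enantiomer of Ph-pybox is taken to give the 3S product; a pilot run settles the choice.

**Route**

Step 1
Reactants: 1 5,7-dihydroxychroman-4-one
Product: 2 5-hydroxy-7-(triisopropylsilyloxy)chroman-4-one
Conditions: TIPSCl (1.05 equiv), imidazole, DMF, 0 °C → rt
Reagents that add atoms: triisopropylsilyl chloride, CC(C)[Si](Cl)(C(C)C)C(C)C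
Why: Silyl ether formation is selective for the free, more acidic 7-OH because the 5-OH is locked in a hydrogen bond to the peri carbonyl and is hindered.

Step 2
Reactants: 2 5-hydroxy-7-(triisopropylsilyloxy)chroman-4-one
Product: 3 5-methoxy-7-(triisopropylsilyloxy)chroman-4-one
Conditions: MeOH, PPh3, DIAD, THF, 0 °C → rt
Reagents that add atoms: methanol, CO
Why: A Mitsunobu reaction methylates the chelated phenol under neutral conditions, so the base-labile aryl silyl ether para to the ketone is not cleaved.

Step 3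
Reactants: 3 5-methoxy-7-(triisopropylsilyloxy)chroman-4-one
Product: 5 rac-3-bromo-5-methoxy-7-(triisopropylsilyloxy)chroman-4-one, via silyl enol ether 4 (not isolated)
Conditions: TMSOTf, Et3N, CH2Cl2, 0 °C; then NBS, THF, −78 °C
Reagents that add atoms: N-bromosuccinimide, BrN1C(=O)CCC1=O
Why: Soft enolisation gives an enol silane whose C3 is far more nucleophilic than the oxygenated ring A, so electrophilic α-bromination of the silyl enol ether occurs at C3 only; the new centre is racemic on purpose.

Step 4
Reactants: 6 5-bromo-2-hydroxybenzaldehyde; 7 3-chloro-3-methylbut-1-yne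
Product: 8 5-bromo-2-[(2-methylbut-3-yn-2-yl)oxy]benzaldehyde
Conditions: DBU, CuCl2·2H2O (1 mol %), MeCN, 0 °C → rt
Reagents that add atoms: none
Why: Copper-catalysed propargylic substitution O-alkylates the phenoxide with the tertiary propargylic chloride, where a plain SN2 reaction would fail.

Step 5
Reactants: 8 5-bromo-2-[(2-methylbut-3-yn-2-yl)oxy]benzaldehyde
Product: 10 5-bromo-2-[(2-methylbut-3-yn-2-yl)oxy]phenol, via aryl formate 9 (not isolated)
Conditions: mCPBA, CH2Cl2, 0 °C → rt; then K2CO3 (cat.), MeOH, rt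
Reagents that add atoms: mCPBA, OOC(=O)c1cccc(Cl)c1
Why: In this Baeyer–Villiger (Dakin-type) oxidation the ortho-alkoxyaryl group migrates in preference to hydrogen, the alkyne is inert to the peracid, and methanolysis of the formate frees the phenol meta to bromine with the other oxygen already alkylated.

Step 6
Reactants: 10 5-bromo-2-[(2-methylbut-3-yn-2-yl)oxy]phenol
Product: 11 [5-bromo-2-[(2-methylbut-3-yn-2-yl)oxy]phenoxy](tert-butyl)dimethylsilane
Conditions: TBSCl, imidazole, DMF, rt
Reagents that add atoms: tert-butyldimethylsilyl chloride, CC(C)(C)[Si](C)(C)Cl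
Why: Standard silyl ether formation on the only free phenol; no silyl scrambling is possible because the neighbouring oxygen carries the propargyl group.

Step 7
Reactants: 11 [5-bromo-2-[(2-methylbut-3-yn-2-yl)oxy]phenoxy](tert-butyl)dimethylsilane
Product: 13 6-bromo-8-(tert-butyldimethylsilyloxy)-2,2-dimethyl-2H-chromene, via allenylphenol 12 (not isolated)
Conditions: PhNEt2, 185 °C
Reagents that add atoms: none
Why: Aromatic propargyl Claisen rearrangement to the only free ortho position, then 1,5-hydrogen shift and oxa-6π electrocyclisation, closes the 2H-pyran ring; a silyl shift between the two neighbouring oxygens would be harmless because only the isomer with the free OH next to the allene can cyclise.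

Step 8
Reactants: 13 6-bromo-8-(tert-butyldimethylsilyloxy)-2,2-dimethyl-2H-chromene (1.5 equiv); 5 rac-3-bromo-5-methoxy-7-(triisopropylsilyloxy)chroman-4-one
Product: 16 (3S)-3-[8-(tert-butyldimethylsilyloxy)-2,2-dimethyl-2H-chromen-6-yl]-5-methoxy-7-(triisopropylsilyloxy)chroman-4-one, via arylmagnesium bromide 14 (not isolated), via arylzinc iodide 15 (not isolated)
Conditions: Mg, THF, 45 °C; ZnI2, THF, rt; then 5, NiCl2·DME (10 mol %), Ph-pybox (13 mol %, antipode chosen for the 3S product), DME/THF, −30 °C
Reagents that add atoms: none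
Why: Proposed new method: enantioconvergent Negishi arylation of a cyclic α-bromo ketone, in which the chiral nickel/pybox catalyst abstracts bromine from either enantiomer of 5 to give a planar C3 radical (C3 acts as an enolonium equivalent, polarity reversed from the enolate), the radical is captured by the chiral aryl–nickel species and reductive elimination sets C3 as S under catalyst control, while the weakly basic arylzinc at −30 °C leaves the new acidic C3–H untouched; the closest known reaction type is the nickel/pybox-catalysed stereoconvergent Negishi arylation of racemic acyclic α-bromo aryl ketones.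

Step 9
Reactants: 16 (3S)-3-[8-(tert-butyldimethylsilyloxy)-2,2-dimethyl-2H-chromen-6-yl]-5-methoxy-7-(triisopropylsilyloxy)chroman-4-one
Product: 17 (3S)-7-hydroxy-3-(8-hydroxy-2,2-dimethyl-2H-chromen-6-yl)-5-methoxychroman-4-one
Conditions: TBAF, AcOH (1:1), THF, 0 °C
Reagents that add atoms: none
Why: Fluoride-mediated desilylation cleaves both aryl silyl ethers, and the acetic acid buffer keeps the medium non-basic so that C3 neither enolises nor opens by retro-oxa-Michael reaction and the S configuration is kept.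

**Compound list**
1 | 5,7-dihydroxychroman-4-one | O=C1CCOc2cc(O)cc(O)c12 | starting material
2 | 5-hydroxy-7-(triisopropylsilyloxy)chroman-4-one | O=C1CCOc2cc(O[Si](C(C)C)(C(C)C)C(C)C)cc(O)c12 | intermediate
3 | 5-methoxy-7-(triisopropylsilyloxy)chroman-4-one | COc1cc(O[Si](C(C)C)(C(C)C)C(C)C)cc2OCCC(=O)c12 | intermediate
4 | 5-methoxy-4-(trimethylsilyloxy)-7-(triisopropylsilyloxy)-2H-chromene | COc1cc(O[Si](C(C)C)(C(C)C)C(C)C)cc2OCC=C(O[Si](C)(C)C)c12 | intermediate
5 | rac-3-bromo-5-methoxy-7-(triisopropylsilyloxy)chroman-4-one | COc1cc(O[Si](C(C)C)(C(C)C)C(C)C)cc2OCC(Br)C(=O)c12 | intermediate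
6 | 5-bromo-2-hydroxybenzaldehyde | O=Cc1cc(Br)ccc1O | starting material
7 | 3-chloro-3-methylbut-1-yne | CC(C)(Cl)C#C | starting material
8 | 5-bromo-2-[(2-methylbut-3-yn-2-yl)oxy]benzaldehyde | O=Cc1cc(Br)ccc1OC(C)(C)C#C | intermediate
9 | 5-bromo-2-[(2-methylbut-3-yn-2-yl)oxy]phenyl formate | O=COc1cc(Br)ccc1OC(C)(C)C#C | intermediate
10 | 5-bromo-2-[(2-methylbut-3-yn-2-yl)oxy]phenol | Oc1cc(Br)ccc1OC(C)(C)C#C | intermediate
11 | [5-bromo-2-[(2-methylbut-3-yn-2-yl)oxy]phenoxy](tert-butyl)dimethylsilane | CC(C)(C)[Si](C)(C)Oc1cc(Br)ccc1OC(C)(C)C#C | intermediate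
12 | 4-bromo-2-(tert-butyldimethylsilyloxy)-6-(3-methylbuta-1,2-dien-1-yl)phenol | CC(C)(C)[Si](C)(C)Oc1cc(Br)cc(C=C=C(C)C)c1O | intermediate
13 | 6-bromo-8-(tert-butyldimethylsilyloxy)-2,2-dimethyl-2H-chromene | CC(C)(C)[Si](C)(C)Oc1cc(Br)cc2C=CC(C)(C)Oc12 | intermediate
14 | [8-(tert-butyldimethylsilyloxy)-2,2-dimethyl-2H-chromen-6-yl]magnesium bromide | CC(C)(C)[Si](C)(C)Oc1cc([Mg]Br)cc2C=CC(C)(C)Oc12 | intermediate
15 | [8-(tert-butyldimethylsilyloxy)-2,2-dimethyl-2H-chromen-6-yl]zinc iodide | CC(C)(C)[Si](C)(C)Oc1cc([Zn]I)cc2C=CC(C)(C)Oc12 | intermediate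
16 | (3S)-3-[8-(tert-butyldimethylsilyloxy)-2,2-dimethyl-2H-chromen-6-yl]-5-methoxy-7-(triisopropylsilyloxy)chroman-4-one | COc1cc(O[Si](C(C)C)(C(C)C)C(C)C)cc2c1C(=O)[C@@H](c1cc(O[Si](C)(C)C(C)(C)C)c3c(c1)C=CC(C)(C)O3)CO2 | intermediate
17 | (3S)-7-hydroxy-3-(8-hydroxy-2,2-dimethyl-2H-chromen-6-yl)-5-methoxychroman-4-one | COc1cc(O)cc2c1C(=O)[C@@H](c1cc(O)c3c(c1)C=CC(C)(C)O3)CO2 | target

**Totals**
Total step count: 9. Longest linear sequence: 6 steps (steps 4, 5, 6, 7, 8, 9).

**Three steps most likely to fail**

Step 8 (the enantioconvergent coupling). The cyclic bromide 5 may lose HBr to give the chromone, the nickel enolate may expel the ring aryloxide, or the enantioselectivity on a cyclic substrate may be low. The fallback sets out from 3 and 13 and separates bond formation from stereocontrol. A palladium-catalysed ketone α-arylation (Pd(OAc)2, XPhos, K3PO4, toluene, 80 °C) joins 3 and 13 to give rac-3-[8-(tert-butyldimethylsilyloxy)-2,2-dimethyl-2H-chromen-6-yl]-5-methoxy-7-(triisopropylsilyloxy)chroman-4-one F1. Soft enolisation (TMSOTf, Et3N, CH2Cl2, 0 °C) converts it into 3-[8-(tert-butyldimethylsilyloxy)-2,2-dimethyl-2H-chromen-6-yl]-5-methoxy-4-(trimethylsilyloxy)-7-(triisopropylsilyloxy)-2H-chromene F2. A catalytic enantioselective protonation of this enol silane (chiral BINOL-derived N-triflyl thiophosphoramide, phenol as the stoichiometric proton source, toluene, rt) then sets C3 and comes back to the route at 16.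

Step 3 (α-bromination). Ring A is strongly activated, so bromination at C6 or C8, or double bromination, may compete, and 5 may lose HBr on silica. The fallback sets out from 3 and avoids electrophilic bromine. Oxidative α-tosyloxylation with PhI(OH)OTs (MeCN, 60 °C) gives rac-5-methoxy-4-oxo-7-(triisopropylsilyloxy)chroman-3-yl 4-methylbenzenesulfonate F3. Displacement of the tosylate with LiBr (acetone, 50 °C) comes back to the route at 5.

Step 2 (methylation of the chelated 5-OH). The peri hydroxyl may react too slowly in the Mitsunobu reaction, and forcing conditions may cost the 7-O-silyl group. The fallback sets out from 1 and uses a benzyl relay. BnBr and K2CO3 in acetone give 7-(benzyloxy)-5-hydroxychroman-4-one F4. MeI and K2CO3 in DMF give 7-(benzyloxy)-5-methoxychroman-4-one F5. Hydrogenolysis (H2, 10% Pd/C, EtOAc) gives 7-hydroxy-5-methoxychroman-4-one F6. Silylation with TIPSCl and imidazole then comes back to the route at 3.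

**Further compounds**
F1 | step 8 | rac-3-[8-(tert-butyldimethylsilyloxy)-2,2-dimethyl-2H-chromen-6-yl]-5-methoxy-7-(triisopropylsilyloxy)chroman-4-one | COc1cc(O[Si](C(C)C)(C(C)C)C(C)C)cc2c1C(=O)C(c1cc(O[Si](C)(C)C(C)(C)C)c3c(c1)C=CC(C)(C)O3)CO2
F2 | step 8 | 3-[8-(tert-butyldimethylsilyloxy)-2,2-dimethyl-2H-chromen-6-yl]-5-methoxy-4-(trimethylsilyloxy)-7-(triisopropylsilyloxy)-2H-chromene | COc1cc(O[Si](C(C)C)(C(C)C)C(C)C)cc2c1C(O[Si](C)(C)C)=C(c1cc(O[Si](C)(C)C(C)(C)C)c3c(c1)C=CC(C)(C)O3)CO2
F3 | step 3 | rac-5-methoxy-4-oxo-7-(triisopropylsilyloxy)chroman-3-yl 4-methylbenzenesulfonate | COc1cc(O[Si](C(C)C)(C(C)C)C(C)C)cc2OCC(OS(=O)(=O)c3ccc(C)cc3)C(=O)c12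
F4 | step 2 | 7-(benzyloxy)-5-hydroxychroman-4-one | O=C1CCOc2cc(OCc3ccccc3)cc(O)c12
F5 | step 2 | 7-(benzyloxy)-5-methoxychroman-4-one | COc1cc(OCc3ccccc3)cc2OCCC(=O)c12
F6 | step 2 | 7-hydroxy-5-methoxychroman-4-one | COc1cc(O)cc2OCCC(=O)c12
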